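## Retrosynthetic overview
1. The acetate goes on last. The C6=C7 butenolide alkene comes from a selenoxide elimination, and the cyclopropane from an OH-directed Simmons–Smith reaction on a Z-C4=C5 cyclooctene.
2. The lactone is turned round late. A 5-(silyloxymethyl)butyrolactone with its C=O on the C6 side is reduced, its glycol is cleaved, and the new lactol is oxidised so that C=O ends on C7.
3. Key step: the eight-membered ring forms by Claisen [3,3] ring expansion of a 2-methylene-6-[(E)-propenyl]tetrahydropyran. This makes C2–C3 and sets C3.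
4. The pyran comes from a 6-exo selenoetherification. Its carbons come from an anti-aldol with crotonaldehyde, a Wittig methylenation, and a Michael addition of the (R)-citronellal hydrazone azaenolate to (S)-5-(silyloxymethyl)butenolide.
5. Ring order: γ-lactone (bought) → tetrahydropyran → cyclooctenone → cyclopropane → transposed butenolide.

Assumption: both chiral starting materials are bought enantiopure; my locants are C1 = OAc carbon, C2 = ring CH2, C3 = CHCH3, C4/C5 = cyclopropane CH (C5 next to the lactone), C6/C7 = lactone β/α carbons of the target, C8 = ring CH bearing the side chain, C10/C11 = the lactone carbons on C6/C7, C1' = side-chain CH(CH3).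

## Route

Step 1
Reactants: 1 (R)-citronellal
Product: 2 (R)-citronellal N,N-dimethylhydrazone (E at C=N)
Conditions: Me2NNH2 (1.2 equiv), MgSO4, CH2Cl2, 0 °C to rt
Reagents that add atoms: N,N-dimethylhydrazine, CN(C)N
Why: Hydrazone condensation gives a non-self-condensing azaenolate precursor for C8, and the bought centre C1' is not touched.

Step 2
Reactants: 3 (S)-5-(hydroxymethyl)furan-2(5H)-one
Product: 4 (S)-5-(tert-butyldiphenylsilyloxymethyl)furan-2(5H)-one
Conditions: TBDPSCl, imidazole, CH2Cl2, 0 °C to rt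
Reagents that add atoms: tert-butyldiphenylsilyl chloride, CC(C)(C)[Si](Cl)(c1ccccc1)c1ccccc1
Why: Silylation gives a base-stable, poorly leaving and bulky group that shields one butenolide face, and no stereocentre changes.

Step 3
Reactants: 2 (R)-citronellal N,N-dimethylhydrazone; 4 (S)-5-(tert-butyldiphenylsilyloxymethyl)furan-2(5H)-one
Product: 7 lactone hydrazone (4R,5S)-5-(TBDPS-oxymethyl)-4-[(1S,2R)-1-(dimethylhydrazonomethyl)-2,6-dimethylhept-5-enyl]dihydrofuran-2(3H)-one, via lithio azaenolate 5 (not isolated), via lithium lactone enolate 6 (not isolated)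
Conditions: LDA (1.05 equiv), THF, 0 °C; then 4, −78 °C; AcOH quench at −78 °C
Reagents that add atoms: none
Why: In this azaenolate Michael addition the nucleophile enters anti to the CH2OSi group, which sets C7, and the staggered transition state that holds the branched side chain anti to the ring C=C sets C8 (S), so both centres are dictated by the bought lactone centre.

Step 4
Reactants: 7 lactone hydrazone
Product: 8 lactone aldehyde (2S,3R)-3,7-dimethyl-2-[(2S,3R)-5-oxo-2-(TBDPS-oxymethyl)tetrahydrofuran-3-yl]oct-6-enal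
Conditions: sat. aq. oxalic acid, Et2O, rt (two phases)
Reagents that add atoms: water, O
Why: Mild two-phase hydrazone hydrolysis frees the C1 aldehyde without enolising C8, and the silyl ether, lactone and alkene are inert.

Step 5
Reactants: 8 lactone aldehyde
Product: 9 vinyl lactone (4R,5S)-4-[(3S,4R)-4,8-dimethylnona-1,7-dien-3-yl]-5-(TBDPS-oxymethyl)dihydrofuran-2(3H)-one
Conditions: Ph3PCH3Br, KHMDS, THF, −78 to 0 °C
Reagents that add atoms: methyltriphenylphosphonium bromide, C[P+](c1ccccc1)(c1ccccc1)c1ccccc1.[Br-]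
Why: Wittig methylenation brings in C2, because the aldehyde reacts far faster than the lactone, and a cold salt-poor ylide keeps C8 intact.

Step 6
Reactants: 9 vinyl lactone; 10 (E)-crotonaldehyde
Product: 12 anti-aldol adduct (3R,4S,5S)-lactone carrying at C3 (= C6) an (R,E)-1-hydroxybut-2-enyl group trans to the C4 (= C7) substituent, via lithium enolate 11 (not isolated)
Conditions: LDA, THF, −78 °C; then 10, −78 °C; AcOH quench at −78 °C
Reagents that add atoms: none
Why: In this Zimmerman–Traxler lithium aldol the ring-locked E(O)-enolate adds 1,2 from the face anti to the C7 substituent, which sets C6 trans, and its chair gives the anti carbinol at C5, the epimer that places the propenyl group axial in the pyran.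

Step 7
Reactants: 12 anti-aldol adduct
Product: 13 phenylselenomethyl tetrahydropyran lactone (pyran trans-fused to the γ-lactone at C6–C7; C5 propenyl axial; C8 side chain equatorial; C1 CH2SePh equatorial)
Conditions: N-(phenylseleno)phthalimide (1.2 equiv), CSA (10 mol %), CH2Cl2, 0 °C to rt
Reagents that add atoms: N-(phenylseleno)phthalimide, O=C1c2ccccc2C(=O)N1[Se]c1ccccc1
Why: In this 6-exo Markovnikov phenylselenoetherification seleniranium formation is reversible on every alkene, only the vinyl group has an OH within reach, and the new C1 centre is erased in the next step.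

Step 8
Reactants: 13 phenylselenomethyl tetrahydropyran lactone
Product: 16 keto lactone (Z)-cyclooct-4-enone (C1=O; C4=C5) trans-fused at C6–C7 to the 5-(TBDPS-oxymethyl)-γ-lactone with 3R methyl group, via selenoxide 14 (not isolated), via methylene tetrahydropyran 15 (not isolated)
Conditions: NaIO4, NaHCO3, MeOH–H2O, 0 °C to rt; crude selenoxide, Et3N, N,N-dimethylacetamide, 220 °C, sealed tube
Reagents that add atoms: none
Why: Selenoxide syn-elimination gives the allyl vinyl ether, and its Claisen [3,3] ring expansion through a chair–chair (bicyclo[3.3.1]-like) transition state with the axial (E)-propenyl group forms C2–C3 and the Z alkene and sets C3 (R) by chirality transfer from C5.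

Step 9
Reactants: 16 keto lactone
Product: 17 triol (C1-OH R and cis to the C8 side chain; C6-CH2OH; C7-CH(OH)CH2OTBDPS)
Conditions: DIBAL-H (6 equiv), CH2Cl2, −78 to 0 °C; Rochelle salt
Reagents that add atoms: none
Why: Hydride reduction attacks the ketone at −78 °C from the face anti to the C8 side chain, which sets C1, and on warming takes the lactone to the diol, bringing C10 to its final CH2O level.

Step 10
Reactants: 17 triol
Product: 18 cyclopropane triol (bicyclo[6.1.0]nonane; the new CH2 on the face of C1-OH and C6-CH2OH)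
Conditions: Et2Zn, CH2I2, CH2Cl2, −20 to 0 °C
Reagents that add atoms: diiodomethane, ICI
Why: In this Furukawa-modified Simmons–Smith reaction the zinc alkoxides of the homoallylic C10-OH and the transannular C1-OH lie on one face, so they deliver CH2 to the ring alkene faster than to the remote trisubstituted alkene and set C4 and C5.

Step 11
Reactants: 18 cyclopropane triol
Product: 20 transposed lactol (C11H(OH)–O–C10H2; C1-OH free), via tetraol 19 (not isolated)
Conditions: TBAF, THF, rt; then pH 7 buffer, NaIO4, 0 °C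
Reagents that add atoms: none
Why: Fluoride desilylation followed by Malaprade cleavage of the only 1,2-diol gives the C11 aldehyde, which closes on C10-OH because C1-OH lies on the opposite face, and this also removes the spent carbinol centre.

Step 12
Reactants: 20 transposed lactol
Product: 21 hydroxy lactone (γ-lactone with C=O on C7; trans-fused; C1-OH free)
Conditions: TEMPO (10 mol %), PhI(OAc)2 (1.2 equiv), CH2Cl2, rt
Reagents that add atoms: none
Why: TEMPO oxoammonium oxidation takes the lactol far faster than the hindered secondary C1-OH and leaves the alkene and cyclopropane alone.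

Step 13
Reactants: 21 hydroxy lactone
Product: 24 hydroxy butenolide (deacetyl target), via C7 selenide 22 (not isolated), via C7 selenoxide 23 (not isolated)
Conditions: LDA (2.5 equiv), THF, −78 to −30 °C; PhSeBr, −78 °C; then 30% H2O2, pyridine, CH2Cl2, 0 °C to rt
Reagents that add atoms: none
Why: In this α-selenenylation and selenoxide syn-elimination selenium enters the enolate on the C6–H face, and only C6–H can reach syn-coplanarity because the five-membered ring clamps the C6–C7 torsion, so C6=C7 forms and C8 is kept.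

Step 14
Reactants: 24 hydroxy butenolide
Product: 25 target CNP0018922.1
Conditions: Ac2O, pyridine, DMAP, CH2Cl2, rt
Reagents that add atoms: acetic anhydride, CC(=O)OC(C)=O
Why: DMAP-catalysed acetylation of the only free hydroxyl proceeds with retention at C1.

## Compound list
1 | (R)-citronellal | O=CC[C@H](C)CCC=C(C)C | starting material
2 | (R)-citronellal N,N-dimethylhydrazone | CN(C)/N=C/C[C@H](C)CCC=C(C)C | intermediate
3 | (S)-5-(hydroxymethyl)furan-2(5H)-one | O=C1C=C[C@@H](CO)O1 | starting material
4 | (S)-5-(TBDPS-oxymethyl)furan-2(5H)-one | O=C1C=C[C@@H](CO[Si](c2ccccc2)(c2ccccc2)C(C)(C)C)O1 | intermediate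
5 | lithio azaenolate of 2 | [Li]N(N(C)C)/C=C/[C@H](C)CCC=C(C)C | intermediate
6 | lithium lactone enolate (Michael adduct) | [Li]OC1=C[C@H]([C@@H](/C=N/N(C)C)[C@H](C)CCC=C(C)C)[C@@H](CO[Si](c2ccccc2)(c2ccccc2)C(C)(C)C)O1 | intermediate
7 | lactone hydrazone | O=C1C[C@H]([C@@H](/C=N/N(C)C)[C@H](C)CCC=C(C)C)[C@@H](CO[Si](c2ccccc2)(c2ccccc2)C(C)(C)C)O1 | intermediate
8 | lactone aldehyde | O=C1C[C@H]([C@@H](C=O)[C@H](C)CCC=C(C)C)[C@@H](CO[Si](c2ccccc2)(c2ccccc2)C(C)(C)C)O1 | intermediate
9 | vinyl lactone | O=C1C[C@H]([C@@H](C=C)[C@H](C)CCC=C(C)C)[C@@H](CO[Si](c2ccccc2)(c2ccccc2)C(C)(C)C)O1 | intermediate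
10 | (E)-crotonaldehyde | C/C=C/C=O | starting material
11 | lithium enolate of 9 | [Li]OC1=C[C@H]([C@@H](C=C)[C@H](C)CCC=C(C)C)[C@@H](CO[Si](c2ccccc2)(c2ccccc2)C(C)(C)C)O1 | intermediate
12 | anti-aldol adduct | O=C1[C@@H]([C@H](O)/C=C/C)[C@H]([C@@H](C=C)[C@H](C)CCC=C(C)C)[C@@H](CO[Si](c2ccccc2)(c2ccccc2)C(C)(C)C)O1 | intermediate
13 | phenylselenomethyl tetrahydropyran lactone | O=C1[C@H]2[C@@H](/C=C/C)O[C@H](C[Se]c3ccccc3)[C@@H]([C@H](C)CCC=C(C)C)[C@@H]2[C@@H](CO[Si](c3ccccc3)(c3ccccc3)C(C)(C)C)O1 | intermediate
14 | selenoxide of 13 | O=C1[C@H]2[C@@H](/C=C/C)O[C@H](C[Se](=O)c3ccccc3)[C@@H]([C@H](C)CCC=C(C)C)[C@@H]2[C@@H](CO[Si](c3ccccc3)(c3ccccc3)C(C)(C)C)O1 | intermediate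
15 | 2-methylene tetrahydropyran lactone | O=C1[C@H]2[C@@H](/C=C/C)OC(=C)[C@@H]([C@H](C)CCC=C(C)C)[C@@H]2[C@@H](CO[Si](c3ccccc3)(c3ccccc3)C(C)(C)C)O1 | intermediate
16 | keto lactone (cyclooct-4-enone) | O=C1C[C@@H](C)/C=C\[C@@H]2C(=O)O[C@H](CO[Si](c3ccccc3)(c3ccccc3)C(C)(C)C)[C@H]2[C@@H]1[C@H](C)CCC=C(C)C | intermediate
17 | triol | O[C@@H]1C[C@@H](C)/C=C\[C@H](CO)[C@@H]([C@H](O)CO[Si](c2ccccc2)(c2ccccc2)C(C)(C)C)[C@@H]1[C@H](C)CCC=C(C)C | intermediate
18 | cyclopropane triol | O[C@@H]1C[C@@H](C)[C@@H]2C[C@@H]2[C@H](CO)[C@@H]([C@H](O)CO[Si](c3ccccc3)(c3ccccc3)C(C)(C)C)[C@@H]1[C@H](C)CCC=C(C)C | intermediate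
19 | tetraol | O[C@@H]1C[C@@H](C)[C@@H]2C[C@@H]2[C@H](CO)[C@@H]([C@H](O)CO)[C@@H]1[C@H](C)CCC=C(C)C | intermediate
20 | transposed lactol (anomers) | O[C@@H]1C[C@@H](C)[C@@H]2C[C@@H]2[C@@H]3COC(O)[C@H]3[C@@H]1[C@H](C)CCC=C(C)C | intermediate
21 | hydroxy lactone | O[C@@H]1C[C@@H](C)[C@@H]2C[C@@H]2[C@@H]3COC(=O)[C@H]3[C@@H]1[C@H](C)CCC=C(C)C | intermediate
22 | C7 phenylselenide | O[C@@H]1C[C@@H](C)[C@@H]2C[C@@H]2[C@@H]3COC(=O)[C@]3([Se]c4ccccc4)[C@@H]1[C@H](C)CCC=C(C)C | intermediate
23 | C7 selenoxide | O[C@@H]1C[C@@H](C)[C@@H]2C[C@@H]2[C@@H]3COC(=O)[C@]3([Se](=O)c4ccccc4)[C@@H]1[C@H](C)CCC=C(C)C | intermediate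
24 | hydroxy butenolide (deacetyl target) | O[C@@H]1C[C@@H](C)[C@@H]2C[C@@H]2C2=C(C(=O)OC2)[C@@H]1[C@H](C)CCC=C(C)C | intermediate
25 | target CNP0018922.1 (1R,3R,4S,5S,8S,1'R) | CC(=O)O[C@@H]1C[C@@H](C)[C@@H]2C[C@@H]2C2=C(C(=O)OC2)[C@@H]1[C@H](C)CCC=C(C)C | target

## Step count and risks
Total steps: 14. Longest linear sequence: 13 (steps 1 and 3–14).

**Step 3 is the most fragile.**
- The basic azaenolate may deprotonate 4 at C5, add 1,2, or give poor control at C8.
- The fallback sets out from 1 and 4 and returns at 8, replacing the lithium chemistry by a Lewis-acid Mukaiyama–Michael addition.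
- Compound 1 with TBSOTf/Et3N gives the Z-configured TBS enol ether of citronellal F1.
- F1 is added to 4 with catalytic TBSOTf in CH2Cl2 at −78 °C. It still enters anti to the CH2OSi group, through an open transition state.
- This gives the silyl ketene acetal aldehyde F2, which a citric acid work-up converts into 8.

**Step 8 is second.**
- Benzeneselenenic acid and the very high temperature can isomerise 15 to the endocyclic enol ether or degrade it before it rearranges.
- The fallback sets out from 12 and returns at 15, then 16. It makes the allyl vinyl ether by a base-induced E2 elimination, so that 15 can be isolated and rearranged on its own.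
- NIS in MeCN at 0 °C closes 12 to the iodomethyl tetrahydropyran lactone F3.
- DBU in toluene at 100 °C eliminates HI from F3 to give 15.
- Compound 15 is then heated in degassed xylene in base-washed glass, or under microwave heating, to give 16.

**Step 13 is third.**
- The tertiary C7–H next to the branched C8 may resist LDA, and the lithium alkoxide can disturb the lactone.
- The fallback sets out from 21 and returns at 24, using soft enolisation and a palladium β-hydride elimination (Saegusa–Ito) in place of selenium chemistry.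
- TMSOTf/Et3N converts 21 into the bis-silylated ketene acetal F4.
- Pd(OAc)2 in MeCN gives the butenolide trimethylsilyl ether F5.
- Dilute citric acid in MeOH frees 24.

## Further compounds
F1 | step 3 | (R,Z)-tert-butyl(3,7-dimethylocta-1,6-dienyloxy)dimethylsilane | CC(C)(C)[Si](C)(C)O/C=C\[C@H](C)CCC=C(C)C
F2 | step 3 | silyl ketene acetal aldehyde (2-TBSO-4,5-dihydrofuran form of 8) | CC(C)(C)[Si](C)(C)OC1=C[C@H]([C@@H](C=O)[C@H](C)CCC=C(C)C)[C@@H](CO[Si](c2ccccc2)(c2ccccc2)C(C)(C)C)O1
F3 | step 8 | iodomethyl tetrahydropyran lactone | O=C1[C@H]2[C@@H](/C=C/C)O[C@H](CI)[C@@H]([C@H](C)CCC=C(C)C)[C@@H]2[C@@H](CO[Si](c3ccccc3)(c3ccccc3)C(C)(C)C)O1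
F4 | step 13 | bis-silylated ketene acetal of 21 | C[Si](C)(C)O[C@@H]1C[C@@H](C)[C@@H]2C[C@@H]2[C@@H]3COC(O[Si](C)(C)C)=C3[C@@H]1[C@H](C)CCC=C(C)C
F5 | step 13 | butenolide trimethylsilyl ether | C[Si](C)(C)O[C@@H]1C[C@@H](C)[C@@H]2C[C@@H]2C2=C(C(=O)OC2)[C@@H]1[C@H](C)CCC=C(C)C
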